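## Retrosynthetic overview
- Target **1** comes from tri‑O‑benzyl compound **2** by one hydrogenolysis that removes the 7‑, 4'‑ and guaiacyl 4‑O‑benzyl groups.
- **2** comes from an anodic dehydrogenative [3+2] annulation of 7,4'‑di‑O‑benzyltaxifolin (**3**) with (E)‑4‑O‑benzylconiferyl alcohol (**4**). This step forms the C8–C2' bond and the C7–O3' bond, so the dihydrobenzofuran ring is built last, onto the intact chromanone.
- The flavanonol C2/C3 stereocentres are carried in unchanged from (+)‑taxifolin (**5**). The trans‑benzofuran centres (C7, C8) arise from the E‑alkene geometry plus substrate bias from the C2 stereocentre. The wrong diastereomer is removed by chromatography.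
- **3** comes from **5** by regioselective dibenzylation. **4** comes from ferulic acid (**6**) via benzyl 4‑O‑benzylferulate (**7**) and DIBAL reduction.

Assumptions: commercial (+)‑taxifolin is (2R,3R), the same configuration as the flavanonol in the target. The 7,4'‑dibenzyl ether is assumed separable from the 7,3'‑ and 7,3',4'‑benzyl ethers.

## Route

**Step 1**
Reactants: **6** (E)‑ferulic acid
Product: **7** benzyl (E)‑4‑O‑benzylferulate
Conditions: BnBr (2.5 equiv), K2CO3 (3 equiv), DMF, rt, 12 h
Reagents that add atoms: benzyl bromide, BrCc1ccccc1
Why: SN2 alkylation of the carboxylate and the phenoxide (Williamson‑type); the E‑alkene is untouched.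

**Step 2**
Reactants: **7**
Product: **4** (E)‑4‑O‑benzylconiferyl alcohol
Conditions: DIBAL‑H (3 equiv), CH2Cl2, −78 °C → 0 °C
Reagents that add atoms: none
Why: DIBAL reduces the cinnamate ester 1,2 to the allylic alcohol and leaves the alkene and aryl benzyl ether intact. The benzyl alcohol by‑product is removed chromatographically.

**Step 3**
Reactants: **5** (+)‑taxifolin
Product: **3** 7,4'‑di‑O‑benzyl‑(2R,3R)‑taxifolin (3'‑OH, 5‑OH and 3‑OH free)
Conditions: BnBr (2.1 equiv), K2CO3 (2.2 equiv), DMF, 0 °C → rt, 12 h, then chromatographic separation of the regioisomers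
Reagents that add atoms: benzyl bromide, BrCc1ccccc1
Why: The most acidic 7‑OH alkylates first. Of the catechol oxygens, the 4'‑OH is the more accessible, whereas the 3'‑OH is less accessible and the 5‑OH is chelated, so 7,4'‑dialkylation is expected as the major diether (Williamson). The cold, brief base exposure is chosen to avoid C2/C3 epimerisation, so the (2R,3R) centres are retained.

**Step 4**
Reactants: **3** (1 equiv) and **4** (2.5 equiv)
Product: **2** (2R,3R)‑flavanonol‑fused trans‑2,3‑dihydrobenzofuran, tri‑O‑benzyl (7R,8S)
Conditions: undivided cell, graphite(+)|Pt(−), constant current 5 mA (~3 F/mol), nBu4NBF4 (0.1 M), HFIP/MeCN (1:4), rt, N2; then preparative HPLC to separate the (7S,8R) diastereomer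
Reagents that add atoms: none (H2 is evolved at the cathode)
Why: The free 3'‑OH is the only phenol that can close the five‑membered ring, because C4' carries OBn and is blocked. The new trans stereocentres follow from the E‑alkene plus a modest bias from the adjacent (2R)‑flavanonol centre (expected dr about 1.5–3:1), and the diastereomers are separated.
Proposed new method: Anodic oxidation of the electron‑rich 4‑benzyloxystyrene **4** in HFIP gives its radical cation. The nucleophilic ortho carbon C2' of the phenol in **3** attacks C8 (anti‑Markovnikov), which leaves a p‑alkoxybenzyl radical at C7. Further oxidation gives the stabilised benzylic cation, and the 3'‑OH closes onto it (5‑exo) to give the trans‑dihydrobenzofuran. This is closest to known anodic or Ag2O‑mediated phenol–styrene and phenol–indole [3+2] annulations (for example the methyl ferulate neolignan dimerisation). It is new in being applied to an unprotected polyhydroxy flavanonol, at a hindered C2' position next to a stereogenic substituent, with diastereocontrol from that remote centre.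

**Step 5**
Reactants: **2**
Product: **1** target
Conditions: H2 (1 atm), Pd(OH)2/C (20 wt%), EtOAc/MeOH 1:1, rt, 3 h
Reagents that add atoms: none
Why: Hydrogenolysis cleaves the three aryl benzyl ethers (7‑O, 4'‑O and the guaiacyl 4‑O). The ketone, the 3‑OH and the 5‑OH survive, and no stereocentre is touched, since the only stereocentres are the four already set.

## Compound list
1 | target: (2R,3R)‑flavanonol with a trans (7R,8S) 2‑(4‑hydroxy‑3‑methoxyphenyl)‑3‑hydroxymethyl‑dihydrobenzofuran fused at the B ring (CID21589839) | COc1cc([C@@H]2Oc3c(O)ccc([C@H]4Oc5cc(O)cc(O)c5C(=O)[C@@H]4O)c3[C@H]2CO)ccc1O | target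
2 | 7,4',4''‑tri‑O‑benzyl derivative of 1 | COc1cc([C@@H]2Oc3c(OCc4ccccc4)ccc([C@H]4Oc5cc(OCc6ccccc6)cc(O)c5C(=O)[C@@H]4O)c3[C@H]2CO)ccc1OCc1ccccc1 | intermediate
3 | 7,4'‑di‑O‑benzyl‑(2R,3R)‑taxifolin | c1ccccc1COc1ccc([C@H]2Oc3cc(OCc4ccccc4)cc(O)c3C(=O)[C@@H]2O)cc1O | intermediate
4 | (E)‑4‑O‑benzylconiferyl alcohol | OC/C=C/c1ccc(OCc2ccccc2)c(OC)c1 | intermediate
5 | (+)‑taxifolin, (2R,3R)‑dihydroquercetin | Oc1ccc([C@H]2Oc3cc(O)cc(O)c3C(=O)[C@@H]2O)cc1O | starting material
6 | (E)‑ferulic acid | O=C(O)/C=C/c1ccc(O)c(OC)c1 | starting material
7 | benzyl (E)‑4‑O‑benzylferulate | O=C(OCc1ccccc1)/C=C/c1ccc(OCc2ccccc2)c(OC)c1 | intermediate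

## Totals
Total steps: 5. Longest linear sequence: 4 (6 → 7 → 4 → 2 → 1).

## Three steps most likely to fail
1. **Step 4 (proposed new step).** Risks are low diastereoselectivity, alkene self‑coupling, over‑oxidation of the product, and attack at C5'/C6' instead of C2'.
 Fallback (known chemistry): Ag2O‑mediated oxidative phenoxyl/alkene coupling of **3** and **4** in CH2Cl2/MeCN, as used for dihydrobenzofuran neolignans. This replaces anodic radical‑cation chemistry with stoichiometric single‑electron oxidation and phenoxyl radical coupling, with the same separation of diastereomers.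
2. **Step 3.** Risks are poor 4'‑ versus 3'‑selectivity and base‑induced C2 epimerisation.
 Fallback: benzylate the 7‑OH selectively (1.1 equiv BnBr), form the 3',4'‑O‑diphenylmethylene ketal (Ph2CCl2), then open it regioselectively with DIBAL‑H to give a separable 4'‑O‑benzhydryl/3'‑OH compound. Carry this through Step 4 and remove the benzhydryl group in the final hydrogenolysis.
3. **Step 5.** Pd hydrogenolysis could also cleave the benzylic C7–O bond of the dihydrobenzofuran.
 Fallback: BCl3 with pentamethylbenzene as cation scavenger, CH2Cl2, −78 °C, a Lewis‑acid debenzylation that avoids Pd/H2.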